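**Plan**

- Retrosynthetic cuts: first the four O-alkyl groups masking the phenols; then O1–C8a and C4–C4a of the chromone, which separates ring A as 3,5-dimethoxybenzyne from the enol of a ring B α-formylacetate; then the formyl carbon (C2) and the ring B aryl–CH2 bond; then the styrene C=C and the carbinol–aryl bond; then the aryl–C bond at the stereocentre, leading to a 6-bromo-7-alkoxycoumarin and 4-bromoresorcinol.
- Enabling feature: ring A is fused to ring C through the neighbouring bonds O1–C8a and C4–C4a and carries oxygen on C5, directly beside C4a. This is the pattern left when an oxygen nucleophile and an acyl group add across a 3-alkoxyaryne.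
- Forward order: a lactone ring is built on ring B, used to install the third aryl group and the stereocentre, and opened again. The chain is completed by aryl Grignard addition and dehydration to the E-styrene, the acetate and formyl carbons are added, ring C is closed last with ring A delivered whole, and the phenols are unmasked.
- Stereochemistry: the single stereocentre comes from a rhodium/(R)-Segphos conjugate addition of the 4-isopropoxyphenyl group to C4 of the coumarin. It is never a reacting centre afterwards, and every later base is too weak to remove its proton. The E alkene arises by dehydration into conjugation.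

Key step: step 13

Assumption: the rhodium/(R)-Segphos catalyst is taken to add the aryl group to the same face of this coumarin as it does with simple coumarins, which corresponds to R at C4; if the sense proves opposite, (S)-Segphos is used and nothing else changes.

**Route**

Step 1
Reactants: 1 4-bromoresorcinol
Product: 2 6-bromo-7-hydroxy-2H-chromen-2-one
Conditions: DL-malic acid, conc. H2SO4, 110 °C
Reagents that add atoms: DL-malic acid, OC(CC(=O)O)C(=O)O
Why: Pechmann condensation, in which malic acid loses CO and water to give formylacetic acid, which attacks the one free ring position ortho to one hydroxyl and para to the other and then lactonises, so that bromine ends at C6 and the free hydroxyl at C7.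

Step 2
Reactants: 2 6-bromo-7-hydroxy-2H-chromen-2-one
Product: 3 6-bromo-7-isopropoxy-2H-chromen-2-one
Conditions: 2-bromopropane, K2CO3, DMF, 60 °C
Reagents that add atoms: 2-bromopropane, CC(C)Br
Why: Williamson etherification of the acidic phenol under carbonate conditions that leave the lactone intact.

Step 3
Reactants: 3 6-bromo-7-isopropoxy-2H-chromen-2-one; 4 4-isopropoxyphenylboronic acid (excess)
Product: 5 (4R)-6-bromo-7-isopropoxy-4-(4-isopropoxyphenyl)chroman-2-one
Conditions: Rh(acac)(C2H4)2 (3 mol %), (R)-Segphos, dioxane/H2O (10:1), 60 °C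
Reagents that add atoms: none
Why: Hayashi–Miyaura rhodium-catalysed asymmetric 1,4-addition of an arylboronic acid to a coumarin, in which the aryl group passes from Segphos-bound monovalent rhodium to one face of C4 and sets the stereocentre as R, while the aryl bromide is inert to this catalyst.

Step 4
Reactants: 5 (4R)-6-bromo-7-isopropoxy-4-(4-isopropoxyphenyl)chroman-2-one
Product: 6 (4R)-6-bromo-7-isopropoxy-4-(4-isopropoxyphenyl)chroman-2-ol (both C2 epimers)
Conditions: i-Bu2AlH, toluene, −78 °C; aq. KNaC4H4O6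
Reagents that add atoms: none
Why: Partial reduction of a lactone with i-Bu2AlH, whose aluminium hemiacetal is stable at −78 °C and gives the lactol on work-up, leaving the bromide, the ethers and the C4 stereocentre untouched.

Step 5
Reactants: 6 (4R)-6-bromo-7-isopropoxy-4-(4-isopropoxyphenyl)chroman-2-ol; 7 2,4-dimethoxyphenylmagnesium bromide (THF solution, 3 equiv)
Product: 9 4-bromo-2-[(1R)-3-(2,4-dimethoxyphenyl)-3-hydroxy-1-(4-isopropoxyphenyl)propyl]-5-isopropoxyphenol (both carbinol epimers), via ring-opened aldehyde phenoxide 8 (not isolated)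
Conditions: THF, 0 °C → rt; aq. NH4Cl
Reagents that add atoms: none
Why: Grignard addition, in which the first equivalent deprotonates the lactol so that it opens to the aldehyde and a second adds to the carbonyl group, the uncontrolled carbinol centre being of no account because step 7 removes it.

Step 6
Reactants: 9 4-bromo-2-[(1R)-3-(2,4-dimethoxyphenyl)-3-hydroxy-1-(4-isopropoxyphenyl)propyl]-5-isopropoxyphenol
Product: 10 (3R)-3-(5-bromo-2,4-diisopropoxyphenyl)-1-(2,4-dimethoxyphenyl)-3-(4-isopropoxyphenyl)propan-1-ol (both carbinol epimers)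
Conditions: 2-bromopropane, K2CO3, DMF, 50 °C
Reagents that add atoms: 2-bromopropane, CC(C)Br
Why: Williamson etherification that is selective for the phenol, since K2CO3 ionises the phenol but not the secondary alcohol.

Step 7
Reactants: 10 (3R)-3-(5-bromo-2,4-diisopropoxyphenyl)-1-(2,4-dimethoxyphenyl)-3-(4-isopropoxyphenyl)propan-1-ol
Product: 11 1-bromo-5-[(1R,2E)-3-(2,4-dimethoxyphenyl)-1-(4-isopropoxyphenyl)prop-2-en-1-yl]-2,4-diisopropoxybenzene
Conditions: Burgess reagent, THF, 50 °C
Reagents that add atoms: none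
Why: Burgess dehydration, in which the sulfamate ester of this electron-rich benzylic alcohol eliminates under neutral conditions toward the only β-hydrogens (the CH2 group) to give the conjugated E-styrene, the absence of acid sparing the allylic stereocentre.

Step 8
Reactants: 11 1-bromo-5-[(1R,2E)-3-(2,4-dimethoxyphenyl)-1-(4-isopropoxyphenyl)prop-2-en-1-yl]-2,4-diisopropoxybenzene
Product: 12 methyl 2-{5-[(1R,2E)-3-(2,4-dimethoxyphenyl)-1-(4-isopropoxyphenyl)prop-2-en-1-yl]-2,4-diisopropoxyphenyl}acetate
Conditions: BrZnCH2CO2Me (separately prepared THF solution), Pd(dba)2 (2 mol %), P(t-Bu)3, THF, rt → 50 °C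
Reagents that add atoms: (2-methoxy-2-oxoethyl)zinc bromide, COC(=O)C[Zn]Br
Why: Palladium-catalysed α-arylation of a zinc ester enolate (Negishi-type coupling of a Reformatsky reagent), in which zerovalent palladium with P(t-Bu)3 inserts into the electron-rich aryl bromide and the neutral zinc enolate is too weakly basic to touch the doubly benzylic allylic C–H.

Step 9
Reactants: 12 methyl 2-{5-[(1R,2E)-3-(2,4-dimethoxyphenyl)-1-(4-isopropoxyphenyl)prop-2-en-1-yl]-2,4-diisopropoxyphenyl}acetate
Product: 14 methyl 2-{5-[(1R,2E)-3-(2,4-dimethoxyphenyl)-1-(4-isopropoxyphenyl)prop-2-en-1-yl]-2,4-diisopropoxyphenyl}-3-hydroxyprop-2-enoate (enol of the α-formyl ester), via lithium ester enolate 13 (not isolated)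
Conditions: LiN(SiMe3)2 (1.3 equiv), THF, −78 °C; HCO2Me, −78 → 0 °C; aq. NH4Cl
Reagents that add atoms: methyl formate, COC=O
Why: Crossed Claisen condensation (α-formylation) of the ester enolate with methyl formate, driven by formation of the stabilised enolate of the product, with a silylamide base strong enough for the arylacetate CH2 but too weak and hindered to remove the allylic diarylmethine proton, so that configuration and alkene position should hold.

Step 10
Reactants: 15 3,5-dimethoxyphenol
Product: 16 3,5-dimethoxyphenyl N-isopropylcarbamate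
Conditions: i-PrNCO, Et3N (cat.), CH2Cl2, rt
Reagents that add atoms: isopropyl isocyanate, CC(C)N=C=O
Why: Base-catalysed addition of a phenol to an isocyanate, giving an N-monosubstituted carbamate that serves as directing group and can later be removed by elimination.

Step 11
Reactants: 16 3,5-dimethoxyphenyl N-isopropylcarbamate
Product: 20 3,5-dimethoxy-2-(trimethylsilyl)phenyl N-isopropylcarbamate, via N-silyl carbamate 17 (not isolated), via ortho-lithiated carbamate 18 (not isolated), via N-silyl aryl silane 19 (not isolated)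
Conditions: t-BuMe2SiOTf, TMEDA, Et2O, 0 °C → rt; n-BuLi, TMEDA, −78 °C; Me3SiCl, −78 °C → rt; aq. NaHSO4
Reagents that add atoms: chlorotrimethylsilane, C[Si](C)(C)Cl
Why: Directed ortho-metalation, in which, after silylation of the N–H, the carbamate and the adjacent methoxy group together direct lithiation to C2 in preference to C4 between the two methoxy groups, the chlorosilane traps the aryllithium and the N–Si bond is hydrolysed on acidic work-up.

Step 12
Reactants: 20 3,5-dimethoxy-2-(trimethylsilyl)phenyl N-isopropylcarbamate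
Product: 22 3,5-dimethoxy-2-(trimethylsilyl)phenyl trifluoromethanesulfonate, via silyl phenol 21 (not isolated)
Conditions: DBU, Et2NH, MeCN, 40 °C; then PhNTf2, rt
Reagents that add atoms: N-phenylbis(trifluoromethanesulfonimide), O=S(=O)(N(c1ccccc1)S(=O)(=O)C(F)(F)F)C(F)(F)F
Why: E1cB cleavage of the N-monosubstituted carbamate by DBU with capture of the isocyanate by Et2NH, followed in the same flask by O-sulfonylation of the phenoxide with PhNTf2, a standard entry to ortho-silylaryl triflates.

Step 13
Reactants: 14 methyl 2-aryl-3-hydroxyprop-2-enoate (the enol from step 9); 22 3,5-dimethoxy-2-(trimethylsilyl)phenyl trifluoromethanesulfonate (1.5 equiv)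
Product: 25 3-{5-[(1R,2E)-3-(2,4-dimethoxyphenyl)-1-(4-isopropoxyphenyl)prop-2-en-1-yl]-2,4-diisopropoxyphenyl}-5,7-dimethoxy-4H-chromen-4-one, via 3,5-dimethoxybenzyne 23 (not isolated), via aryl anion adduct 24 (not isolated)
Conditions: CsF (4 equiv), THF, 65 °C
Reagents that add atoms: none
Why: Proposed new method: fluoride removes the silyl group of 22 with loss of triflate to give the aryne and also deprotonates enol 14; the enolate oxygen adds to the aryne carbon remote from the methoxy group (the future C8a), and the aryl anion formed at C4a attacks the cis-disposed ester carbonyl and expels methoxide, which is neutralised by the hydrogen fluoride formed at the outset. The closest known reaction type is the fluoride-induced annulation of arynes with salicylate esters to xanthones, of which this is the open-chain vinylogous counterpart, together with aryne insertion into the C–O bond of carboxylic acids. Ring C closes by 6-exo-trig acyl substitution, which needs the Z enol ether that the chelated enolate supplies. No stereocentre is formed, and the existing one is spared because the only strong base, the aryl anion, is consumed intramolecularly. Two selectivities are required: attack through oxygen and not through the α-carbon of the ambident enolate, favoured by the fully substituted α-carbon flanked by an ortho-isopropoxyaryl group and by the charge on the formyl oxygen, and aryne regiochemistry, fixed by the inductive effect of the methoxy group next to the triple bond, which places the anion beside it. THF at moderate temperature is chosen so that acyl capture outruns protonation of the aryl anion.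

Step 14
Reactants: 25 3-{5-[(1R,2E)-3-(2,4-dimethoxyphenyl)-1-(4-isopropoxyphenyl)prop-2-en-1-yl]-2,4-diisopropoxyphenyl}-5,7-dimethoxy-4H-chromen-4-one
Product: 26 caraganin B
Conditions: BCl3, CH2Cl2, −78 → 0 °C; cold aq. NaHCO3
Reagents that add atoms: none
Why: Lewis-acid ether cleavage, in which BCl3 removes the secondary alkyl aryl ethers and, through chelation with the C4 carbonyl, the peri methyl ether on C5, while unchelated methyl ethers survive at 0 °C and the cold basic quench limits acid-promoted addition of the freed ortho phenol to the styrene.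

**Compound list**

1 | 4-bromoresorcinol | Oc1ccc(Br)c(O)c1 | starting material
2 | 6-bromo-7-hydroxy-2H-chromen-2-one | O=c1ccc2cc(Br)c(O)cc2o1 | intermediate
3 | 6-bromo-7-isopropoxy-2H-chromen-2-one | CC(C)Oc1cc2oc(=O)ccc2cc1Br | intermediate
4 | 4-isopropoxyphenylboronic acid | CC(C)Oc1ccc(B(O)O)cc1 | starting material
5 | (4R)-6-bromo-7-isopropoxy-4-(4-isopropoxyphenyl)chroman-2-one | O=C1C[C@H](c2ccc(OC(C)C)cc2)c2cc(Br)c(OC(C)C)cc2O1 | intermediate
6 | (4R)-6-bromo-7-isopropoxy-4-(4-isopropoxyphenyl)chroman-2-ol, both C2 epimers | OC1C[C@H](c2ccc(OC(C)C)cc2)c2cc(Br)c(OC(C)C)cc2O1 | intermediate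
7 | 2,4-dimethoxyphenylmagnesium bromide | COc1ccc([Mg]Br)c(OC)c1 | starting material
8 | bromomagnesium phenoxide of (3R)-3-(5-bromo-2-hydroxy-4-isopropoxyphenyl)-3-(4-isopropoxyphenyl)propanal | O=CC[C@H](c1ccc(OC(C)C)cc1)c1cc(Br)c(OC(C)C)cc1O[Mg]Br | intermediate
9 | 4-bromo-2-[(1R)-3-(2,4-dimethoxyphenyl)-3-hydroxy-1-(4-isopropoxyphenyl)propyl]-5-isopropoxyphenol, both carbinol epimers | COc1ccc(C(O)C[C@H](c2ccc(OC(C)C)cc2)c2cc(Br)c(OC(C)C)cc2O)c(OC)c1 | intermediate
10 | (3R)-3-(5-bromo-2,4-diisopropoxyphenyl)-1-(2,4-dimethoxyphenyl)-3-(4-isopropoxyphenyl)propan-1-ol, both carbinol epimers | COc1ccc(C(O)C[C@H](c2ccc(OC(C)C)cc2)c2cc(Br)c(OC(C)C)cc2OC(C)C)c(OC)c1 | intermediate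
11 | 1-bromo-5-[(1R,2E)-3-(2,4-dimethoxyphenyl)-1-(4-isopropoxyphenyl)prop-2-en-1-yl]-2,4-diisopropoxybenzene | COc1ccc(/C=C/[C@H](c2ccc(OC(C)C)cc2)c2cc(Br)c(OC(C)C)cc2OC(C)C)c(OC)c1 | intermediate
12 | methyl 2-{5-[(1R,2E)-3-(2,4-dimethoxyphenyl)-1-(4-isopropoxyphenyl)prop-2-en-1-yl]-2,4-diisopropoxyphenyl}acetate | COc1ccc(/C=C/[C@H](c2ccc(OC(C)C)cc2)c2cc(CC(=O)OC)c(OC(C)C)cc2OC(C)C)c(OC)c1 | intermediate
13 | lithium enolate of 12 (ketene acetal form) | COc1ccc(/C=C/[C@H](c2ccc(OC(C)C)cc2)c2cc(C=C(OC)O[Li])c(OC(C)C)cc2OC(C)C)c(OC)c1 | intermediate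
14 | methyl 2-{5-[(1R,2E)-3-(2,4-dimethoxyphenyl)-1-(4-isopropoxyphenyl)prop-2-en-1-yl]-2,4-diisopropoxyphenyl}-3-hydroxyprop-2-enoate (enol geometry not fixed, in equilibrium with the aldehyde) | COc1ccc(/C=C/[C@H](c2ccc(OC(C)C)cc2)c2cc(C(=CO)C(=O)OC)c(OC(C)C)cc2OC(C)C)c(OC)c1 | intermediate
15 | 3,5-dimethoxyphenol | COc1cc(O)cc(OC)c1 | starting material
16 | 3,5-dimethoxyphenyl N-isopropylcarbamate | COc1cc(OC)cc(OC(=O)NC(C)C)c1 | intermediate
17 | 3,5-dimethoxyphenyl N-(tert-butyldimethylsilyl)-N-isopropylcarbamate | COc1cc(OC)cc(OC(=O)N(C(C)C)[Si](C)(C)C(C)(C)C)c1 | intermediate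
18 | 2-lithio-3,5-dimethoxyphenyl N-(tert-butyldimethylsilyl)-N-isopropylcarbamate | [Li]c1c(OC)cc(OC)cc1OC(=O)N(C(C)C)[Si](C)(C)C(C)(C)C | intermediate
19 | 3,5-dimethoxy-2-(trimethylsilyl)phenyl N-(tert-butyldimethylsilyl)-N-isopropylcarbamate | COc1cc(OC)c([Si](C)(C)C)c(OC(=O)N(C(C)C)[Si](C)(C)C(C)(C)C)c1 | intermediate
20 | 3,5-dimethoxy-2-(trimethylsilyl)phenyl N-isopropylcarbamate | COc1cc(OC)c([Si](C)(C)C)c(OC(=O)NC(C)C)c1 | intermediate
21 | 3,5-dimethoxy-2-(trimethylsilyl)phenol (present as its DBU salt) | COc1cc(O)c([Si](C)(C)C)c(OC)c1 | intermediate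
22 | 3,5-dimethoxy-2-(trimethylsilyl)phenyl trifluoromethanesulfonate | COc1cc(OC)c([Si](C)(C)C)c(OS(=O)(=O)C(F)(F)F)c1 | intermediate
23 | 3,5-dimethoxybenzyne | COC1=CC(OC)=CC#C1 | intermediate
24 | cesium aryl anion formed by O-arylation of the enolate of 14 (Z enol ether, carbanion at the future C4a) | COc1ccc(/C=C/[C@H](c2ccc(OC(C)C)cc2)c2cc(/C(C(=O)OC)=C/Oc3cc(OC)cc(OC)[c-]3)c(OC(C)C)cc2OC(C)C)c(OC)c1.[Cs+] | intermediate
25 | 3-{5-[(1R,2E)-3-(2,4-dimethoxyphenyl)-1-(4-isopropoxyphenyl)prop-2-en-1-yl]-2,4-diisopropoxyphenyl}-5,7-dimethoxy-4H-chromen-4-one | COc1ccc(/C=C/[C@H](c2ccc(OC(C)C)cc2)c2cc(-c3coc4cc(OC)cc(OC)c4c3=O)c(OC(C)C)cc2OC(C)C)c(OC)c1 | intermediate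
26 | caraganin B, 3-{5-[(1R,2E)-3-(2,4-dimethoxyphenyl)-1-(4-hydroxyphenyl)prop-2-en-1-yl]-2,4-dihydroxyphenyl}-5-hydroxy-7-methoxy-4H-chromen-4-one | COc1ccc(/C=C/[C@H](c2ccc(O)cc2)c2cc(-c3coc4cc(OC)cc(O)c4c3=O)c(O)cc2O)c(OC)c1 | target

**Count**

Total steps: 14. Longest linear sequence: 11 steps (steps 1–9, 13 and 14); the aryne precursor branch (steps 10–12) joins at step 13.

**Steps most likely to fail**

Step 13 (new method). The ambident enolate may be arylated at carbon, after which the aryl anion closes onto the formyl group and the four-membered alkoxide fragments, a net insertion of the aryne into the C–C bond. Alternatively, the aryl anion may be protonated before it reaches the ester, leaving an open aryl enol ether. Cycloaddition of the aryne with the styrene may also consume material. The fallback uses known chemistry and forms the same two bonds to ring A. It sets out from ester 12, which LiOH in THF/MeOH/H2O should hydrolyse to 2-{5-[(1R,2E)-3-(2,4-dimethoxyphenyl)-1-(4-isopropoxyphenyl)prop-2-en-1-yl]-2,4-diisopropoxyphenyl}acetic acid F1. Heating F1 with triflate 22 and CsF in THF at 125 °C in a sealed tube applies the established insertion of an aryne into the C–O bond of a carboxylic acid: O-arylation, attack of the aryl anion on the aryl ester carbonyl, and opening of the four-membered ring. With the same aryne regiochemistry this should give the 2-hydroxy-4,6-dimethoxyphenyl ketone (deoxybenzoin) F2. Warming F2 with N,N-dimethylformamide dimethyl acetal supplies C2 and closes ring C, and the route is rejoined at 25.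

Step 14. Once the hydroxyl ortho to the side chain is free, acid present at the quench may protonate the electron-rich styrene, and the phenol may add to the benzylic cation to give a 2,4-diarylchroman. Friedel–Crafts isopropylation of the resorcinol rings and loss of an unchelated methyl ether are lesser risks. The fallback masks that one phenol with a group BCl3 does not cleave, and sets out from diol 9.
- t-BuCOCl and Et3N in CH2Cl2 at 0 °C should acylate the phenol selectively to give the pivalate carbinol F3.
- Steps 7, 8, 9 and 13 are then repeated in this series: Burgess dehydration to the pivalate styrene F4, zinc enolate coupling to the pivalate arylacetate F5, formylation to the pivalate enol F6, and aryne annulation to the pivalate chromone F7.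
- BCl3 then removes the two isopropyl groups and the C5 methyl group to give 4'-O-pivaloyl caraganin B F8, in which the critical phenol is still acylated and cannot cyclise.
- K2CO3 in MeOH at room temperature cleaves the pivalate under basic conditions and the route is rejoined at 26.

Step 3. The C7 alkoxy group lowers the electrophilicity of the coumarin, so protodeboronation of 4 may outpace insertion, or facial selectivity may be incomplete. The fallback moves the asymmetric arylation to a more reactive acyclic enone and sets out from 1.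
- 2-Bromopropane and K2CO3 in DMF give 1-bromo-2,4-diisopropoxybenzene F9.
- Vilsmeier–Haack formylation (POCl3, DMF), para to one alkoxy group and ortho to the other, gives 5-bromo-2,4-diisopropoxybenzaldehyde F10.
- Claisen–Schmidt condensation with 2',4'-dimethoxyacetophenone (KOH, EtOH) gives the E-chalcone F11.
- Rhodium-catalysed asymmetric 1,4-addition of 4 ([RhCl(C2H4)2]2, a chiral bicyclo[2.2.2]octa-2,5-diene ligand, KOH, dioxane/H2O), with the ligand antipode chosen to deliver the R configuration, gives the β,β-diaryl ketone F12.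
- NaBH4 in MeOH reduces F12 to carbinol 10, where the route is rejoined at step 7; steps 2–6 are then not needed.

**Further compounds**

F1 | step 13 | 2-{5-[(1R,2E)-3-(2,4-dimethoxyphenyl)-1-(4-isopropoxyphenyl)prop-2-en-1-yl]-2,4-diisopropoxyphenyl}acetic acid | COc1ccc(/C=C/[C@H](c2ccc(OC(C)C)cc2)c2cc(CC(=O)O)c(OC(C)C)cc2OC(C)C)c(OC)c1
F2 | step 13 | 2-{5-[(1R,2E)-3-(2,4-dimethoxyphenyl)-1-(4-isopropoxyphenyl)prop-2-en-1-yl]-2,4-diisopropoxyphenyl}-1-(2-hydroxy-4,6-dimethoxyphenyl)ethan-1-one | COc1ccc(/C=C/[C@H](c2ccc(OC(C)C)cc2)c2cc(CC(=O)c3c(O)cc(OC)cc3OC)c(OC(C)C)cc2OC(C)C)c(OC)c1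
F3 | step 14 | 4-bromo-2-[(1R)-3-(2,4-dimethoxyphenyl)-3-hydroxy-1-(4-isopropoxyphenyl)propyl]-5-isopropoxyphenyl pivalate, both carbinol epimers | COc1ccc(C(O)C[C@H](c2ccc(OC(C)C)cc2)c2cc(Br)c(OC(C)C)cc2OC(=O)C(C)(C)C)c(OC)c1
F4 | step 14 | 4-bromo-2-[(1R,2E)-3-(2,4-dimethoxyphenyl)-1-(4-isopropoxyphenyl)prop-2-en-1-yl]-5-isopropoxyphenyl pivalate | COc1ccc(/C=C/[C@H](c2ccc(OC(C)C)cc2)c2cc(Br)c(OC(C)C)cc2OC(=O)C(C)(C)C)c(OC)c1
F5 | step 14 | methyl 2-{5-[(1R,2E)-3-(2,4-dimethoxyphenyl)-1-(4-isopropoxyphenyl)prop-2-en-1-yl]-2-isopropoxy-4-(pivaloyloxy)phenyl}acetate | COc1ccc(/C=C/[C@H](c2ccc(OC(C)C)cc2)c2cc(CC(=O)OC)c(OC(C)C)cc2OC(=O)C(C)(C)C)c(OC)c1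
F6 | step 14 | methyl 2-{5-[(1R,2E)-3-(2,4-dimethoxyphenyl)-1-(4-isopropoxyphenyl)prop-2-en-1-yl]-2-isopropoxy-4-(pivaloyloxy)phenyl}-3-hydroxyprop-2-enoate | COc1ccc(/C=C/[C@H](c2ccc(OC(C)C)cc2)c2cc(C(=CO)C(=O)OC)c(OC(C)C)cc2OC(=O)C(C)(C)C)c(OC)c1
F7 | step 14 | 4-(5,7-dimethoxy-4-oxo-4H-chromen-3-yl)-2-[(1R,2E)-3-(2,4-dimethoxyphenyl)-1-(4-isopropoxyphenyl)prop-2-en-1-yl]-5-isopropoxyphenyl pivalate | COc1ccc(/C=C/[C@H](c2ccc(OC(C)C)cc2)c2cc(-c3coc4cc(OC)cc(OC)c4c3=O)c(OC(C)C)cc2OC(=O)C(C)(C)C)c(OC)c1
F8 | step 14 | 4'-O-pivaloyl caraganin B, 2-[(1R,2E)-3-(2,4-dimethoxyphenyl)-1-(4-hydroxyphenyl)prop-2-en-1-yl]-5-hydroxy-4-(5-hydroxy-7-methoxy-4-oxo-4H-chromen-3-yl)phenyl pivalate | COc1ccc(/C=C/[C@H](c2ccc(O)cc2)c2cc(-c3coc4cc(OC)cc(O)c4c3=O)c(O)cc2OC(=O)C(C)(C)C)c(OC)c1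
F9 | step 3 | 1-bromo-2,4-diisopropoxybenzene | CC(C)Oc1ccc(Br)c(OC(C)C)c1
F10 | step 3 | 5-bromo-2,4-diisopropoxybenzaldehyde | CC(C)Oc1cc(OC(C)C)c(C=O)cc1Br
F11 | step 3 | (2E)-3-(5-bromo-2,4-diisopropoxyphenyl)-1-(2,4-dimethoxyphenyl)prop-2-en-1-one | COc1ccc(C(=O)/C=C/c2cc(Br)c(OC(C)C)cc2OC(C)C)c(OC)c1
F12 | step 3 | (3R)-3-(5-bromo-2,4-diisopropoxyphenyl)-1-(2,4-dimethoxyphenyl)-3-(4-isopropoxyphenyl)propan-1-one | COc1ccc(C(=O)C[C@H](c2ccc(OC(C)C)cc2)c2cc(Br)c(OC(C)C)cc2OC(C)C)c(OC)c1
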